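## Retrosynthetic overview

- The target is the (2S)-flavanone; the last step is global removal of four MOM ethers from the fully protected (2S)-flavanone.
- C2–aryl bond and the only stereocentre: Rh-catalysed asymmetric 1,4-addition of a 3,5-bis(MOM-oxy)phenylboronic acid to a 6-farnesyl-5,7-bis(MOM-oxy)chromone.
- C6–farnesyl bond: chelation-directed ortho-C-alkylation of the sodium 5-phenoxide of 5-hydroxy-7-(MOM-oxy)chromone with (2E,6E)-farnesyl bromide. Because the pyranone oxygen is already in place, 6- versus 8-substitution is not left to a ring closure.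
- No ring is built: the chromone bicycle (A/C rings) and the B ring are bought; the C ring is only saturated at C2 in the conjugate addition.
- The boronic acid comes from 5-bromoresorcinol by MOM protection and Br–Li exchange/borylation.

Assumption: 5,7-dihydroxychromone, 5-bromoresorcinol and (2E,6E)-farnesyl bromide are bought as catalogue items, and the (S)-configured biaryl bisphosphine is taken to give the 2S adduct (Hayashi quadrant model, as (S)-BINAP gives (S)-3-arylcyclohexanones); if a test run shows the opposite sense, the antipodal ligand is used.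

## Route

Step 1
Reactants: 1 5-bromoresorcinol (5-bromobenzene-1,3-diol); 2 chloromethyl methyl ether (MOMCl)
Product: 3 1-bromo-3,5-bis(methoxymethoxy)benzene
Conditions: MOMCl (2.5 equiv), i-Pr2NEt (3 equiv), CH2Cl2, 0 °C → rt
Reagents that add atoms: chloromethyl methyl ether (2), COCCl
Why: Williamson-type O-alkylation of both phenols by the reactive α-chloro ether under amine base; no stereocentre is involved.

Step 2
Reactants: 3 1-bromo-3,5-bis(methoxymethoxy)benzene; 4 triisopropyl borate
Product: 7 [3,5-bis(methoxymethoxy)phenyl]boronic acid, via aryllithium 5 (not isolated), via lithium triisopropoxyborate 6 (not isolated)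
Conditions: n-BuLi (1.05 equiv), THF, −78 °C, 15 min; B(Oi-Pr)3, −78 °C → rt; sat. aq NH4Cl
Reagents that add atoms: triisopropyl borate (4), CC(C)OB(OC(C)C)OC(C)C; water, O
Why: Bromine–lithium exchange is much faster than MOM-directed ortho-deprotonation at −78 °C, and the aryllithium is trapped by the borate (electrophilic borylation) and hydrolysed to the boronic acid.

Step 3
Reactants: 8 5,7-dihydroxy-4H-chromen-4-one; 2 chloromethyl methyl ether (MOMCl)
Product: 9 5-hydroxy-7-(methoxymethoxy)-4H-chromen-4-one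
Conditions: MOMCl (1.05 equiv), i-Pr2NEt (1.3 equiv), CH2Cl2/DMF, 0 °C
Reagents that add atoms: chloromethyl methyl ether (2), COCCl
Why: The 7-OH is the acidic, non-chelated phenol while the 5-OH is held in a hydrogen bond to C4=O, so one equivalent of MOMCl gives selective 7-O-alkylation (Williamson etherification).

Step 4
Reactants: 9 5-hydroxy-7-(methoxymethoxy)-4H-chromen-4-one; 10 (2E,6E)-farnesyl bromide
Product: 12 5-hydroxy-7-(methoxymethoxy)-6-[(2E,6E)-3,7,11-trimethyldodeca-2,6,10-trien-1-yl]-4H-chromen-4-one, via sodium chromen-5-olate 11 (not isolated)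
Conditions: NaH (1.1 equiv), toluene, 0 °C → rt; 10 (1.2 equiv), rt → 60 °C
Reagents that add atoms: (2E,6E)-farnesyl bromide (10), CC(C)=CCC/C(C)=C/CC/C(C)=C/CBr
Why: In a non-polar solvent the sodium phenoxide chelated to C4=O is C-alkylated at C6, its only free ortho position, through a cyclic SN2 transition state (ortho-C-allylation of a phenoxide), which fixes 6-regiochemistry and leaves the E,E chain unchanged.

Step 5
Reactants: 12 6-farnesyl-5-hydroxy-7-(methoxymethoxy)chromone; 2 chloromethyl methyl ether (MOMCl)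
Product: 14 5,7-bis(methoxymethoxy)-6-[(2E,6E)-3,7,11-trimethyldodeca-2,6,10-trien-1-yl]-4H-chromen-4-one, via sodium 6-farnesylchromen-5-olate 13 (not isolated)
Conditions: NaH (1.3 equiv), DMF, 0 °C; MOMCl (1.3 equiv), 0 °C → rt
Reagents that add atoms: chloromethyl methyl ether (2), COCCl
Why: Irreversible deprotonation frees the chelated, hindered 5-phenoxide for Williamson O-alkylation, masking the last acidic OH so the later flavanone cannot ring-open through a phenoxide.

Step 6
Reactants: 14 6-farnesyl-5,7-bis(methoxymethoxy)chromone; 7 [3,5-bis(methoxymethoxy)phenyl]boronic acid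
Product: 15 (2S)-2-[3,5-bis(methoxymethoxy)phenyl]-5,7-bis(methoxymethoxy)-6-[(2E,6E)-3,7,11-trimethyldodeca-2,6,10-trien-1-yl]-2,3-dihydro-4H-chromen-4-one
Conditions: [RhOH{(S)-MeO-F12-BIPHEP}]2 (3 mol % Rh), 7 (3 equiv), toluene/H2O 10:1, 40 °C
Reagents that add atoms: [3,5-bis(methoxymethoxy)phenyl]boronic acid (7), OB(O)c1cc(OCOC)cc(OCOC)c1
Why: Rhodium-catalysed asymmetric 1,4-addition (Hayashi–Miyaura) of the arylrhodium to C2 of the chromone, in which the electron-poor C2-symmetric (S)-bisphosphine blocks one enone face so the aryl group is delivered to give the 2S centre, followed by protonation of the rhodium enolate; the isolated trisubstituted alkenes do not insert.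

Step 7
Reactants: 15 (2S)-tetra-MOM flavanone
Product: 16 (2S)-2-(3,5-dihydroxyphenyl)-5,7-dihydroxy-6-[(2E,6E)-3,7,11-trimethyldodeca-2,6,10-trien-1-yl]-2,3-dihydro-4H-chromen-4-one (target)
Conditions: 3 M aq HCl, MeOH/THF, 45 °C, stopped at full conversion
Reagents that add atoms: none
Why: Acid-catalysed acetal exchange (methanolysis) removes all four MOM ethers, and C2 keeps its configuration because retro-oxa-Michael ring opening is a base-mediated process that is slow in dilute acid.

## Compound list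

1 | 5-bromoresorcinol (5-bromobenzene-1,3-diol) | Oc1cc(O)cc(Br)c1 | starting material
2 | chloromethyl methyl ether (MOMCl) | COCCl | starting material
3 | 1-bromo-3,5-bis(methoxymethoxy)benzene | COCOc1cc(Br)cc(OCOC)c1 | intermediate
4 | triisopropyl borate | CC(C)OB(OC(C)C)OC(C)C | starting material
5 | [3,5-bis(methoxymethoxy)phenyl]lithium | [Li]c1cc(OCOC)cc(OCOC)c1 | intermediate
6 | lithium [3,5-bis(methoxymethoxy)phenyl]triisopropoxyborate | [Li+].CC(C)O[B-](OC(C)C)(OC(C)C)c1cc(OCOC)cc(OCOC)c1 | intermediate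
7 | [3,5-bis(methoxymethoxy)phenyl]boronic acid | OB(O)c1cc(OCOC)cc(OCOC)c1 | intermediate
8 | 5,7-dihydroxy-4H-chromen-4-one (5,7-dihydroxychromone) | Oc1cc(O)cc2occc(=O)c12 | starting material
9 | 5-hydroxy-7-(methoxymethoxy)-4H-chromen-4-one | Oc1cc(OCOC)cc2occc(=O)c12 | intermediate
10 | (2E,6E)-farnesyl bromide ((2E,6E)-1-bromo-3,7,11-trimethyldodeca-2,6,10-triene) | CC(C)=CCC/C(C)=C/CC/C(C)=C/CBr | starting material
11 | sodium 7-(methoxymethoxy)-4-oxo-4H-chromen-5-olate | [Na+].[O-]c1cc(OCOC)cc2occc(=O)c12 | intermediate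
12 | 5-hydroxy-7-(methoxymethoxy)-6-[(2E,6E)-3,7,11-trimethyldodeca-2,6,10-trien-1-yl]-4H-chromen-4-one | CC(C)=CCC/C(C)=C/CC/C(C)=C/Cc1c(OCOC)cc2occc(=O)c2c1O | intermediate
13 | sodium 7-(methoxymethoxy)-4-oxo-6-[(2E,6E)-3,7,11-trimethyldodeca-2,6,10-trien-1-yl]-4H-chromen-5-olate | CC(C)=CCC/C(C)=C/CC/C(C)=C/Cc1c(OCOC)cc2occc(=O)c2c1[O-].[Na+] | intermediate
14 | 5,7-bis(methoxymethoxy)-6-[(2E,6E)-3,7,11-trimethyldodeca-2,6,10-trien-1-yl]-4H-chromen-4-one | CC(C)=CCC/C(C)=C/CC/C(C)=C/Cc1c(OCOC)cc2occc(=O)c2c1OCOC | intermediate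
15 | (2S)-2-[3,5-bis(methoxymethoxy)phenyl]-5,7-bis(methoxymethoxy)-6-[(2E,6E)-3,7,11-trimethyldodeca-2,6,10-trien-1-yl]-2,3-dihydro-4H-chromen-4-one | CC(C)=CCC/C(C)=C/CC/C(C)=C/Cc1c(OCOC)cc2c(c1OCOC)C(=O)C[C@@H](c1cc(OCOC)cc(OCOC)c1)O2 | intermediate
16 | (2S)-2-(3,5-dihydroxyphenyl)-5,7-dihydroxy-6-[(2E,6E)-3,7,11-trimethyldodeca-2,6,10-trien-1-yl]-2,3-dihydro-4H-chromen-4-one | CC(C)=CCC/C(C)=C/CC/C(C)=C/Cc1c(O)cc2c(c1O)C(=O)C[C@@H](c1cc(O)cc(O)c1)O2 | target

## Step count and risks

Total step count: 7. Longest linear sequence: 5 steps (8 → 9 → 12 → 14 → 15 → 16, steps 3–7); the boronic acid branch is 2 steps (steps 1–2).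

The three steps most likely to fail:

**Step 4 (ortho-C-farnesylation).** O-alkylation at O5, some C8 attack, SN2′ (branched) product and poor solubility of the sodium salt can all lower the yield. The fallback sets out from 9 and comes back at 12, and replaces phenoxide alkylation by halogenation and cross-coupling. Iodination of 9 with BnMe3N·ICl2/CaCO3 in CH2Cl2–MeOH, directed ortho to the chelated 5-OH, gives 5-hydroxy-6-iodo-7-(methoxymethoxy)-4H-chromen-4-one F1. Separately, 10 is treated with Bu3SnLi (THF, −78 °C) to give tributyl[(2E,6E)-3,7,11-trimethyldodeca-2,6,10-trien-1-yl]stannane F2. Stille coupling of F1 with F2 (Pd2(dba)3, AsPh3, NMP, 50 °C) joins the linear allyl terminus to C6 and gives 12.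

**Step 6 (asymmetric 1,4-addition).** The chromone is electron-rich and flanked at C5, so conversion or ee may be insufficient. The fallback sets out from 14 and comes back at 15, and replaces asymmetric catalysis by kinetic resolution. Addition of 7 with an achiral catalyst ([RhOH(cod)]2, dioxane/H2O, 40 °C) gives racemic 2-[3,5-bis(methoxymethoxy)phenyl]-5,7-bis(methoxymethoxy)-6-farnesylchroman-4-one F3. Asymmetric transfer hydrogenation with RuCl[(R,R)-TsDPEN](p-cymene) and HCO2H/Et3N reduces the (2R)-enantiomer to the (2R,4R)-cis-flavan-4-ol F4 and leaves (2S)-15, which is separated by chromatography (at most 50 % of the material).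

**Step 7 (global MOM removal).** Brønsted acid can add across the farnesyl alkenes or cyclise them onto the flanking 5- or 7-OH (chroman formation). The fallback sets out from 15 and comes back at 16, and avoids free protic acid by trans-protection. TMSOTf/2,2′-bipyridyl in MeCN at 0 °C exchanges the four aryl MOM ethers for trimethylsilyl ethers, giving the (2S)-tetrakis(trimethylsilyloxy) flavanone F5. F5 is then hydrolysed in neutral aqueous MeOH (pH 7 buffer) to 16.

## Further compounds

F1 | step 4 | 5-hydroxy-6-iodo-7-(methoxymethoxy)-4H-chromen-4-one | Oc1c(I)c(OCOC)cc2occc(=O)c12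
F2 | step 4 | tributyl[(2E,6E)-3,7,11-trimethyldodeca-2,6,10-trien-1-yl]stannane | CC(C)=CCC/C(C)=C/CC/C(C)=C/C[Sn](CCCC)(CCCC)CCCC
F3 | step 6 | racemic 2-[3,5-bis(methoxymethoxy)phenyl]-5,7-bis(methoxymethoxy)-6-[(2E,6E)-3,7,11-trimethyldodeca-2,6,10-trien-1-yl]-2,3-dihydro-4H-chromen-4-one | CC(C)=CCC/C(C)=C/CC/C(C)=C/Cc1c(OCOC)cc2c(c1OCOC)C(=O)CC(c1cc(OCOC)cc(OCOC)c1)O2
F4 | step 6 | (2R,4R)-2-[3,5-bis(methoxymethoxy)phenyl]-5,7-bis(methoxymethoxy)-6-[(2E,6E)-3,7,11-trimethyldodeca-2,6,10-trien-1-yl]-3,4-dihydro-2H-chromen-4-ol (2,4-cis) | CC(C)=CCC/C(C)=C/CC/C(C)=C/Cc1c(OCOC)cc2c(c1OCOC)[C@H](O)C[C@H](c1cc(OCOC)cc(OCOC)c1)O2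
F5 | step 7 | (2S)-2-[3,5-bis(trimethylsilyloxy)phenyl]-5,7-bis(trimethylsilyloxy)-6-[(2E,6E)-3,7,11-trimethyldodeca-2,6,10-trien-1-yl]-2,3-dihydro-4H-chromen-4-one | CC(C)=CCC/C(C)=C/CC/C(C)=C/Cc1c(O[Si](C)(C)C)cc2c(c1O[Si](C)(C)C)C(=O)C[C@@H](c1cc(O[Si](C)(C)C)cc(O[Si](C)(C)C)c1)O2
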